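A straight line of product cannot go on in a closed flask: it ends by meeting the charge of starting material. So I ask the ochre run where that line would end in the new flask.

- ochre: starting material 0.50 M; free catalyst 120 mM; run made earlier
- flask: starting material 0.50 M; free catalyst 60 mM; time 3.0 min

ochre run (percent of the starting material charged)

| time / s | product / % | crystals / % |
|---|---|---|
| 10.0 | 8.8 | 0.1 |
| 12.0 | 11.5 | 0 |
| 20.0 | 21.5 | 0 |

(readings scatter by 0.3 percentage points)

- product is meant together with its crystals
- solid, in amounts per volume of the solution: crystals
- the numbers in the tables scatter by 0.3 percentage points (one standard deviation)
- no earlier run changes the charge of free catalyst; that part of a forecast is a guess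

- the product and crystals together standing at 3.0 min, as a percentage of the starting material charged
- concentration of product in solution at 3.0 min, in percent of saturation

I take the run in slow motion. In its first instants, the ochre line drawn back reaches zero at about 3.07 s, a short delay. Then product in the ochre run climbs steadily: the product made per second for each free catalyst charged, the turnover frequency w, reads 0.0529 s⁻¹.

I expect the concentration of starting material to set the order of the rate: while it is ample, the rate is w times the catalyst charged (zero order in starting material); when it is thin, the rate follows it (first order). Scaling with catalyst is a guess. In the new flask, the line reaches the charge at τ = 2.62 min, earlier than 3.0 min. Near that end I expect the new flask to fall behind its line. Were the rate to fall with starting material from the outset, it would stand at 68.1%, so I expect between that and the full charge. The ochre run shows no crystals beyond the scatter up to 0.107 M of product, so saturation lies higher, at a place I cannot read.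

The forecast gives 78% (62% to 97%) and 100% of saturation (72% to 135%), with the words “I lean toward first order, nudged upward”; its figure stands above my lower end.

The flask gives 83.9% and 101% of saturation.

    starting material + free catalyst → catalyst intermediate (k = 0.280 M⁻¹ s⁻¹)
    catalyst intermediate → free catalyst + product (k = 0.110 s⁻¹)
    crystals ⇌ product, rate k3*(cs3 - [product]) while solid is left; crystals form when [product] > cs3 (solubility = 0.190 M, k = 0.550 s⁻¹)

With the making and the using of catalyst intermediate in balance, it stands equal to free catalyst at 0.393 M of starting material (the Michaelis constant); the flask starts above that, with 51.7% of its catalyst as catalyst intermediate at 0.300 min, and ends below it, with 16.7% at 3.00 min. The line of w would pass 114% of the charge at 3.0 min, yet the flask keeps 14% of its starting material. Read at 50 s, the same flask should stand by w at 31.8%; it stands at 30.7%.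

(The earlier runs and the new flask stem from a simulated flask with made-up constants, noise included.)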